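**Retrosynthetic overview**

- The target is the C3 ester of a 3α,4α,7α,11-tetrahydroxyeudesman-8-one. The ester is cut (Yamaguchi) to (2S,3S)-epoxyangelic acid, made from angelic acid by Sharpless epoxidation, and the tetraol; the 7α,11-diol comes from a C7(11)-en-8-one by nucleophilic epoxidation and hydrolysis.
- Feature used: C4 is a methyl carbinol between the oxygenated C3 and the ring-fusion carbon C5, and C8 is a ketone flanked by C9 and C7=C11. A C3-benzyloxy methyl ketone (C4) can therefore start, and a silyl dienol ether (C9=C8–C7=C11) can end, a cation–olefin bicyclisation across an E C5=C10 olefin.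
- Ring order: ring A (C4–C5 bond) and then ring B (C9–C10 bond) close in one SnCl4 step from an acyclic keto-triene whose only stereocentre is C3.
- Precursor: the C4 ketone is released last (MeMgBr on a Weinreb amide) once the dienol ether is in place, so two enolisable ketones are never free together. C1–C10 comes from a Negishi coupling of an alkylzinc with an E-alkenyl iodide; the C7=C11 enone comes from acetylacetone by alkylation, enol triflate and Me2CuLi.

Key step: step 12

Assumption: (R)-3-hydroxyoxolan-2-one (the α-hydroxy lactone of the (R)-malic acid series) is bought as such; all carbons are cited in eudesmane numbering, α being the face opposite the C10 methyl group.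

**Route**

Step 1
Reactants: 1 (R)-3-hydroxyoxolan-2-one
Product: 2 (R)-3-(benzyloxy)oxolan-2-one
Conditions: BnOC(=NH)CCl3 (1.3 equiv), TfOH (5 mol%), CH2Cl2/cyclohexane, 0 °C → rt
Reagents that add atoms: benzyl 2,2,2-trichloroacetimidate, N=C(OCc1ccccc1)C(Cl)(Cl)Cl
Why: Acid-catalysed trichloroacetimidate O-benzylation needs no base, so the α-stereocentre of the lactone (the future C3) should not epimerise.

Step 2
Reactants: 2 (R)-3-(benzyloxy)oxolan-2-one
Product: 3 (2R)-2-(benzyloxy)-4-hydroxy-N-methoxy-N-methylbutanamide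
Conditions: MeNH(OMe)·HCl (3 equiv), AlMe3 (3 equiv), CH2Cl2, 0 °C → rt; aq. KNaC4H4O6
Reagents that add atoms: N,O-dimethylhydroxylamine hydrochloride, CNOC.Cl
Why: Weinreb aminolysis of the lactone by the aluminium amide opens the ring without touching C3 and installs the amide that later becomes the C4 methyl ketone.

Step 3
Reactants: 3 (2R)-2-(benzyloxy)-4-hydroxy-N-methoxy-N-methylbutanamide
Product: 4 (2R)-2-(benzyloxy)-4-iodo-N-methoxy-N-methylbutanamide
Conditions: I2, PPh3, imidazole, CH2Cl2, 0 °C; used promptly
Reagents that add atoms: iodine, [I][I]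
Why: Appel-type iodination of the primary alcohol is fast and neutral and should outrun relactonisation of the γ-hydroxy amide.

Step 4
Reactants: 5 but-2-yn-1-ol
Product: 8 (E)-3-iodobut-2-en-1-ol, via aluminium alkoxide 6 (not isolated), via alkenylzirconocene 7 (not isolated)
Conditions: iBu2AlH (1.0 equiv), THF, 0 °C; Cp2Zr(H)Cl (1.5 equiv), rt; I2, −78 → 0 °C
Reagents that add atoms: iodine, [I][I]
Why: Hydrozirconation–iodinolysis: Zr–H adds syn with zirconium on the methyl-bearing carbon, away from the bulky O-aluminated CH2O group (excess hydride equilibrates the regioisomers toward this one), and iodinolysis with retention gives the E iodide whose geometry becomes that of the C5=C10 olefin.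

Step 5
Reactants: 8 (E)-3-iodobut-2-en-1-ol
Product: 9 (E)-1-bromo-3-iodobut-2-ene
Conditions: CBr4, PPh3, CH2Cl2, 0 °C
Reagents that add atoms: carbon tetrabromide, BrC(Br)(Br)Br
Why: Appel bromination of a primary allylic alcohol proceeds by SN2 without allylic shift and leaves the alkenyl iodide intact.

Step 6
Reactants: 9 (E)-1-bromo-3-iodobut-2-ene; 10 pentane-2,4-dione
Product: 11 3-[(2E)-3-iodobut-2-en-1-yl]pentane-2,4-dione
Conditions: 10 (2 equiv), K2CO3, acetone, rt → 50 °C
Reagents that add atoms: none
Why: C-alkylation of a β-diketone enolate with an allylic bromide forms the C6–C7 bond without regiochemical ambiguity because the diketone is symmetrical.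

Step 7
Reactants: 11 3-[(2E)-3-iodobut-2-en-1-yl]pentane-2,4-dione
Product: 13 (2Z,5E)-3-acetyl-6-iodohepta-2,5-dien-2-yl trifluoromethanesulfonate, via sodium enolate 12 (not isolated)
Conditions: NaH, DME, 0 °C; Tf2O, −78 → 0 °C
Reagents that add atoms: trifluoromethanesulfonic anhydride, O=S(=O)(OS(=O)(=O)C(F)(F)F)C(F)(F)F
Why: Enol triflate formation from the chelated sodium enolate gives the vinylogous acyl triflate, whose double-bond geometry is immaterial because that carbon receives a second methyl group in the next step.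

Step 8
Reactants: 13 (2Z,5E)-3-acetyl-6-iodohepta-2,5-dien-2-yl trifluoromethanesulfonate
Product: 14 3-[(2E)-3-iodobut-2-en-1-yl]-4-methylpent-3-en-2-one
Conditions: Me2CuLi (1.2 equiv, from CuI and MeLi), Et2O/THF, −78 °C, short reaction time; aq. NH4Cl
Reagents that add atoms: methyllithium (delivered as Me2CuLi), C[Li]
Why: Cuprate addition–elimination on the β-triflyloxy enone gives the β,β-dimethyl enone directly in conjugation, and at −78 °C the unactivated alkenyl iodide should not react.

Step 9
Reactants: 4 (2R)-2-(benzyloxy)-4-iodo-N-methoxy-N-methylbutanamide; 14 3-[(2E)-3-iodobut-2-en-1-yl]-4-methylpent-3-en-2-one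
Product: 16 (2R,5E)-2-(benzyloxy)-N-methoxy-N,5-dimethyl-9-oxo-8-(propan-2-ylidene)dec-5-enamide, via alkylzinc iodide 15 (not isolated)
Conditions: Zn dust (activated with BrCH2CH2Br and Me3SiCl), THF, 35 °C; then 14, Pd(PPh3)4 (5 mol%), THF, rt → 40 °C
Reagents that add atoms: none
Why: Negishi coupling of a primary alkylzinc iodide with an alkenyl iodide tolerates the Weinreb amide and the enone and retains olefin geometry, so the C1–C10 bond forms with the E C5=C10 olefin in place.

Step 10
Reactants: 16 (2R,5E)-2-(benzyloxy)-N-methoxy-N,5-dimethyl-9-oxo-8-(propan-2-ylidene)dec-5-enamide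
Product: 18 (2R,5E)-2-(benzyloxy)-9-[(tert-butyldimethylsilyl)oxy]-N-methoxy-N,5-dimethyl-8-(propan-2-ylidene)deca-5,9-dienamide, via lithium dienolate 17 (not isolated)
Conditions: LiN(iPr)2 (1.05 equiv), THF, −78 °C; tBuMe2SiOTf, −78 °C; Et3N, pH 7 buffer
Reagents that add atoms: tert-butyldimethylsilyl trifluoromethanesulfonate, CC(C)(C)[Si](C)(C)OS(=O)(=O)C(F)(F)F
Why: Kinetic enolate O-silylation: the lithium amide removes an α′ proton of the enone methyl group (C9) far faster than the much less acidic α-proton of the Weinreb amide, giving the cross-conjugated 2-silyloxy diene without disturbing C3.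

Step 11
Reactants: 18 (2R,5E)-2-(benzyloxy)-9-[(tert-butyldimethylsilyl)oxy]-N-methoxy-N,5-dimethyl-8-(propan-2-ylidene)deca-5,9-dienamide
Product: 20 (3R,6E)-3-(benzyloxy)-10-[(tert-butyldimethylsilyl)oxy]-6-methyl-9-(propan-2-ylidene)undeca-6,10-dien-2-one, via magnesium hemiaminal 19 (not isolated)
Conditions: MeMgBr (2 equiv), THF, −40 → 0 °C; pH 7 phosphate buffer, 0 °C; Et3N-deactivated silica
Reagents that add atoms: methylmagnesium bromide, C[Mg]Br
Why: Weinreb ketone synthesis stops at the chelated tetrahedral adduct, α-alkoxy Weinreb amides react without loss of configuration, and the silyl dienol ether, which also masks the C8 ketone from the Grignard reagent, should survive the basic reaction and neutral work-up.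

Step 12
Reactants: 20 (3R,6E)-3-(benzyloxy)-10-[(tert-butyldimethylsilyl)oxy]-6-methyl-9-(propan-2-ylidene)undeca-6,10-dien-2-one
Product: 22 3α-benzyloxy-4α-hydroxyeudesm-7(11)-en-8-one (3R,4S,5R,10R), via tin chelate 21 (not isolated)
Conditions: SnCl4 (1.1 equiv), 2,6-di-tert-butyl-4-methylpyridine (0.3 equiv), CH2Cl2 (0.002 M), −78 °C; aq. NaHCO3
Reagents that add atoms: none
Why: Proposed new method: SnCl4 binds the C3 benzyloxy oxygen and the C4 carbonyl oxygen in a five-membered chelate, C5 of the E olefin attacks the activated C4 (C4–C5 bond, ring A) to leave a tertiary cation at C10, the terminal carbon C9 of the silyl dienol ether captures that cation (C9–C10 bond, ring B), and chloride then removes the silyl group from the C8 oxocarbenium ion to release the C7(11)-en-8-one. The closest known reactions are Lewis-acid Prins and carbonyl-ene cyclisations of olefinic ketones (one ring) and acetal- or aldehyde-initiated polyene cyclisations that end on enol ethers or allylsilanes; what is new is a chelated ketone as initiator of a two-ring cascade. Ring A closes through a chair, 6-endo with respect to the C5=C10 olefin and exo with respect to the C4=O bond, and ring B closes through a chair when C9 adds to C10, both enol ether carbons C8 and C9 becoming ring members (6-endo with respect to the enol ether). C4 is set by the chelate, which holds the C3–O bond coplanar with C4=O while C5, tethered through C2, must add from the C2 face, so the C3 oxygen becomes axial, the C4 oxygen equatorial and cis to it, and the C4 methyl axial; C5 follows from the chair of ring A with the C6 branch equatorial, and C10 from anti addition of C4 and C9 across the E olefin, which gives the trans fusion with the C10 methyl axial. The step needs the olefin to beat the more nucleophilic silyl enol ether in the attack on C4 and needs the silyl group to last until the C9–C10 bond has formed; the six-membered chair closure against a ten-membered aldol ring, high dilution against intermolecular aldol addition, and the tert-butyldimethylsilyl group, −78 °C and the hindered pyridine against protodesilylation and tin–silicon exchange should secure this.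

Step 13
Reactants: 22 3α-benzyloxy-4α-hydroxyeudesm-7(11)-en-8-one
Product: 23 3α-benzyloxy-7α,11-epoxy-4α-hydroxyeudesman-8-one (3R,4S,5R,7S,10R)
Conditions: 30% H2O2, NaOH, MeOH, 0 °C → rt
Reagents that add atoms: hydrogen peroxide, OO
Why: Weitz–Scheffer epoxidation: hydroperoxide adds to C11 and the C8 enolate closes the oxirane through C7 with the new C7–O bond axial (α), the arrangement that keeps the bulky C11 carbon equatorial and is not hindered by the β C10 methyl group.

Step 14
Reactants: 23 3α-benzyloxy-7α,11-epoxy-4α-hydroxyeudesman-8-one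
Product: 24 3α-benzyloxy-4α,7α,11-trihydroxyeudesman-8-one
Conditions: 5% aq. HClO4, THF/H2O, 0 °C → rt
Reagents that add atoms: water, O
Why: Acid-catalysed epoxide hydrolysis opens the oxirane at the tertiary C11 while the C7–O bond next to the carbonyl group stays intact, so the 7α configuration is retained in the 7α,11-diol.

Step 15
Reactants: 24 3α-benzyloxy-4α,7α,11-trihydroxyeudesman-8-one
Product: 25 3α,4α,7α,11-tetrahydroxyeudesman-8-one
Conditions: H2 (1 atm), 10% Pd/C, EtOAc, rt
Reagents that add atoms: none
Why: Hydrogenolysis of the benzyl ether is clean at this stage because no olefin remains and tertiary alcohols and the α-hydroxy ketone are stable to the conditions.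

Step 16
Reactants: 26 angelic acid, (Z)-2-methylbut-2-enoic acid
Product: 27 (Z)-2-methylbut-2-en-1-ol
Conditions: LiAlH4, Et2O, 0 °C
Reagents that add atoms: none
Why: LiAlH4 reduction of the α,β-unsaturated acid at low temperature gives the allylic alcohol without Z to E isomerisation or reduction of the olefin.

Step 17
Reactants: 27 (Z)-2-methylbut-2-en-1-ol
Product: 28 [(2R,3S)-2,3-dimethyloxiran-2-yl]methanol
Conditions: Ti(OiPr)4 (10 mol%), D-(−)-diisopropyl tartrate (12 mol%), tBuOOH, 4 Å molecular sieves, CH2Cl2, −20 °C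
Reagents that add atoms: tert-butyl hydroperoxide, CC(C)(C)OO
Why: Sharpless asymmetric epoxidation with the D-(−)-tartrate catalyst delivers oxygen to the olefin face that gives the 2R epoxy alcohol (L-(+)-tartrate gives the 2S series), and stereospecific syn addition to the Z olefin fixes C3 as S.

Step 18
Reactants: 28 [(2R,3S)-2,3-dimethyloxiran-2-yl]methanol
Product: 29 (2S,3S)-2,3-dimethyloxirane-2-carboxylic acid
Conditions: RuCl3·xH2O (2 mol%), NaIO4 (3 equiv), CCl4/MeCN/H2O, 0 °C → rt
Reagents that add atoms: water, O
Why: RuO4-catalysed oxidation of a 2,3-epoxy alcohol to the glycidic acid leaves the oxirane untouched, and the C2 descriptor changes from R to S only through the change in CIP priorities.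

Step 19
Reactants: 25 3α,4α,7α,11-tetrahydroxyeudesman-8-one; 29 (2S,3S)-2,3-dimethyloxirane-2-carboxylic acid
Product: 31 3α-[(2S,3S)-2,3-dimethyloxirane-2-carbonyloxy]-4α,7α,11-trihydroxyeudesman-8-one (CNP0145407.1), via mixed anhydride 30 (not isolated)
Conditions: 29, 2,4,6-Cl3C6H2COCl, Et3N, THF, rt; then 25, DMAP, toluene, rt → 40 °C
Reagents that add atoms: none
Why: Yamaguchi esterification: DMAP transfers the epoxyangeloyl group from the mixed anhydride to the only secondary hydroxyl (C3), while the tertiary hydroxyls at C4, C7 and C11 should not compete and no stereocentre is touched.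

**Compound list**

1 | (R)-3-hydroxyoxolan-2-one | O=C1[C@H](O)CCO1 | starting material
2 | (R)-3-(benzyloxy)oxolan-2-one | O=C1[C@H](OCc2ccccc2)CCO1 | intermediate
3 | (2R)-2-(benzyloxy)-4-hydroxy-N-methoxy-N-methylbutanamide | CON(C)C(=O)[C@H](OCc1ccccc1)CCO | intermediate
4 | (2R)-2-(benzyloxy)-4-iodo-N-methoxy-N-methylbutanamide | CON(C)C(=O)[C@H](OCc1ccccc1)CCI | intermediate
5 | but-2-yn-1-ol | CC#CCO | starting material
6 | diisobutylaluminium but-2-yn-1-olate | CC#CCO[Al](CC(C)C)CC(C)C | intermediate (not isolated)
7 | (E)-alkenylzirconocene chloride of 6 (Zr on C3, trans to CH2O) | CC(C)C[Al](CC(C)C)OC/C=C(C)/[Zr](Cl)(C1C=CC=C1)C1C=CC=C1 | intermediate (not isolated)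
8 | (E)-3-iodobut-2-en-1-ol | OC/C=C(C)/I | intermediate
9 | (E)-1-bromo-3-iodobut-2-ene | BrC/C=C(C)/I | intermediate
10 | pentane-2,4-dione | CC(=O)CC(C)=O | starting material
11 | 3-[(2E)-3-iodobut-2-en-1-yl]pentane-2,4-dione | CC(=O)C(C/C=C(C)/I)C(C)=O | intermediate
12 | sodium (Z)-enolate of 11 | [Na+].C/C([O-])=C(/C(C)=O)C/C=C(C)/I | intermediate (not isolated)
13 | (2Z,5E)-3-acetyl-6-iodohepta-2,5-dien-2-yl trifluoromethanesulfonate | C/C(OS(=O)(=O)C(F)(F)F)=C(/C(C)=O)C/C=C(C)/I | intermediate
14 | 3-[(2E)-3-iodobut-2-en-1-yl]-4-methylpent-3-en-2-one | CC(=O)C(C/C=C(C)/I)=C(C)C | intermediate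
15 | [(3R)-3-(benzyloxy)-4-[methoxy(methyl)amino]-4-oxobutyl]zinc iodide | CON(C)C(=O)[C@H](OCc1ccccc1)CC[Zn]I | intermediate (not isolated)
16 | (2R,5E)-2-(benzyloxy)-N-methoxy-N,5-dimethyl-9-oxo-8-(propan-2-ylidene)dec-5-enamide | CON(C)C(=O)[C@H](OCc1ccccc1)CC/C(C)=C/CC(=C(C)C)C(C)=O | intermediate
17 | lithium cross-conjugated dienolate of 16 (C8–O–Li, C8=C9) | CON(C)C(=O)[C@H](OCc1ccccc1)CC/C(C)=C/CC(=C(C)C)C(=C)O[Li] | intermediate (not isolated)
18 | (2R,5E)-2-(benzyloxy)-9-[(tert-butyldimethylsilyl)oxy]-N-methoxy-N,5-dimethyl-8-(propan-2-ylidene)deca-5,9-dienamide | CON(C)C(=O)[C@H](OCc1ccccc1)CC/C(C)=C/CC(=C(C)C)C(O[Si](C)(C)C(C)(C)C)=C | intermediate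
19 | bromomagnesium N,O-hemiaminal from 18 and MeMgBr (either configuration at the new carbon) | CON(C)C(C)(O[Mg]Br)[C@H](OCc1ccccc1)CC/C(C)=C/CC(=C(C)C)C(O[Si](C)(C)C(C)(C)C)=C | intermediate (not isolated)
20 | (3R,6E)-3-(benzyloxy)-10-[(tert-butyldimethylsilyl)oxy]-6-methyl-9-(propan-2-ylidene)undeca-6,10-dien-2-one | CC(=O)[C@H](OCc1ccccc1)CC/C(C)=C/CC(=C(C)C)C(O[Si](C)(C)C(C)(C)C)=C | intermediate
21 | SnCl4 chelate of 20 (tin bound to the C3 ether and C4 carbonyl oxygens) | CC1=[O+][Sn-2](Cl)(Cl)(Cl)(Cl)[O+](Cc2ccccc2)[C@@H]1CC/C(C)=C/CC(=C(C)C)C(O[Si](C)(C)C(C)(C)C)=C | intermediate (not isolated)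
22 | 3α-benzyloxy-4α-hydroxyeudesm-7(11)-en-8-one | c1ccccc1CO[C@@H]2CC[C@]3(C)CC(=O)C(=C(C)C)C[C@H]3[C@]2(C)O | intermediate
23 | 3α-benzyloxy-7α,11-epoxy-4α-hydroxyeudesman-8-one | c1ccccc1CO[C@@H]2CC[C@]3(C)CC(=O)[C@]4(OC4(C)C)C[C@H]3[C@]2(C)O | intermediate
24 | 3α-benzyloxy-4α,7α,11-trihydroxyeudesman-8-one | c1ccccc1CO[C@@H]2CC[C@]3(C)CC(=O)[C@@](O)(C(C)(C)O)C[C@H]3[C@]2(C)O | intermediate
25 | 3α,4α,7α,11-tetrahydroxyeudesman-8-one | O[C@@H]1CC[C@]2(C)CC(=O)[C@@](O)(C(C)(C)O)C[C@H]2[C@]1(C)O | intermediate
26 | angelic acid, (Z)-2-methylbut-2-enoic acid | C/C=C(/C)C(=O)O | starting material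
27 | (Z)-2-methylbut-2-en-1-ol | C/C=C(/C)CO | intermediate
28 | [(2R,3S)-2,3-dimethyloxiran-2-yl]methanol | C[C@@H]1O[C@]1(C)CO | intermediate
29 | (2S,3S)-2,3-dimethyloxirane-2-carboxylic acid | C[C@@H]1O[C@]1(C)C(=O)O | intermediate
30 | (2S,3S)-2,3-dimethyloxirane-2-carboxylic 2,4,6-trichlorobenzoic anhydride | C[C@@H]1O[C@]1(C)C(=O)OC(=O)c1c(Cl)cc(Cl)cc1Cl | intermediate (not isolated)
31 | 3α-[(2S,3S)-2,3-dimethyloxirane-2-carbonyloxy]-4α,7α,11-trihydroxyeudesman-8-one (3R,4S,5R,7S,10R) | C[C@@H]1O[C@]1(C)C(=O)O[C@@H]1CC[C@]2(C)CC(=O)[C@@](O)(C(C)(C)O)C[C@H]2[C@]1(C)O | target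

**Step count**

Total: 19 steps. Longest linear sequence: 13 steps (5 → 8 → 9 → 11 → 13 → 14 → 16 → 18 → 20 → 22 → 23 → 24 → 25 → 31; steps 4–15 and 19).

**Steps most likely to fail**

1. Step 12 (proposed new method). The silyl enol ether may add to the chelated ketone in place of the olefin (inter- or intramolecular aldol addition). The silyl group may be lost by tin–silicon exchange or protonation before C9–C10 forms. The C10 cation may end by proton loss, or ring A may fold through a boat and erode the C5/C10 configuration relative to C3/C4.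
Fallback, from 20 back to 22, with the two ring closures done separately by known reactions: 20 is desilylated with Bu4NF/AcOH to the diketone (3R,6E)-3-(benzyloxy)-6-methyl-9-(propan-2-ylidene)undec-6-ene-2,10-dione F1, in which the enone carbonyl is inert to Prins chemistry. TiCl4 (CH2Cl2, −78 °C) then effects the chelation-controlled Prins cyclisation of the olefinic α-benzyloxy ketone with chloride capture at C10, giving the ring-A chloro alcohol 3α-benzyloxy-10-chloro-4α-hydroxy-9,10-secoeudesm-7(11)-en-8-one F2. Me3SiOTf/Et3N converts F2, now the only ketone being C8, into the bis(trimethylsilyl) compound F3 (C4 silyl ether and C8 silyl dienol ether). ZnCl2 or TiCl4 then ionises the tertiary chloride for an intramolecular α-tert-alkylation of the silyl enol ether (C9–C10 bond, chair closure with the side chain equatorial, trans fusion expected, any cis isomer removed by chromatography). Dilute acid work-up cleaves the C4 silyl ether and returns 22.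

2. Step 14. Opening of the protonated oxirane at C11 may be diverted into 1,2-acyl migration or proton loss to an isopropenyl carbinol instead of capture by water, and any epoxide of the wrong C7 configuration from step 13 would be carried through.
Fallback, from 22 back to 24, bypassing the epoxide: direct syn-dihydroxylation of the C7=C11 olefin with stoichiometric OsO4 in pyridine/CH2Cl2, which forms the cyclic 7α,11-osmate ester of 22 (hexavalent osmium, bis-pyridine adduct) F4 with the bulky C11 carbon again equatorial; reductive cleavage with aq. NaHSO3 gives 24.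

3. Step 19. Acyl transfer to the axial, neopentyl-like C3 hydroxyl may be slow, so that the mixed anhydride of the α-quaternary epoxy acid decomposes or its oxirane opens before esterification.
Fallback, from 25 and 26 back to 31, with the oxirane made after the ester: angelic acid 26 is activated with 2,4,6-Cl3C6H2COCl/Et3N as angelic 2,4,6-trichlorobenzoic anhydride F5 and transferred with DMAP to 25, giving 3α-angeloyloxy-4α,7α,11-trihydroxyeudesman-8-one F6. The angelate olefin is then epoxidised with dimethyldioxirane (acetone, 0 °C → rt; syn-specific, so only the two cis-methyl/carboxyl epoxides form), and the (2S,3S) diastereomer 31 is separated by chromatography.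

**Further compounds**

F1 | step 12 | (3R,6E)-3-(benzyloxy)-6-methyl-9-(propan-2-ylidene)undec-6-ene-2,10-dione | CC(=O)[C@H](OCc1ccccc1)CC/C(C)=C/CC(=C(C)C)C(C)=O
F2 | step 12 | 3α-benzyloxy-10-chloro-4α-hydroxy-9,10-secoeudesm-7(11)-en-8-one (either C10 epimer) | c1ccccc1CO[C@@H]2CCC(C)(Cl)[C@@H](CC(=C(C)C)C(C)=O)[C@]2(C)O
F3 | step 12 | C4 trimethylsilyl ether and C8 trimethylsilyl dienol ether of F2 | c1ccccc1CO[C@@H]2CCC(C)(Cl)[C@@H](CC(=C(C)C)C(O[Si](C)(C)C)=C)[C@]2(C)O[Si](C)(C)C
F4 | step 14 | cyclic 7α,11-osmate ester of 22 (hexavalent osmium), bis-pyridine adduct | c1ccccc1CO[C@@H]2CC[C@]3(C)CC(=O)[C@]4(O[Os](=O)(=O)OC4(C)C)C[C@H]3[C@]2(C)O.c1ccncc1.c1ccncc1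
F5 | step 19 | (Z)-2-methylbut-2-enoic 2,4,6-trichlorobenzoic anhydride | C/C=C(/C)C(=O)OC(=O)c1c(Cl)cc(Cl)cc1Cl
F6 | step 19 | 3α-angeloyloxy-4α,7α,11-trihydroxyeudesman-8-one | C/C=C(/C)C(=O)O[C@@H]1CC[C@]2(C)CC(=O)[C@@](O)(C(C)(C)O)C[C@H]2[C@]1(C)O
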